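**Retrosynthetic overview**

1. The ten-membered ring is closed last, at C2–C3, by intramolecular alkylation of the C1 methyl-ketone enolate with a (Z)-allylic bromide (target numbering: C1 ketone, C4=C5, O6 lactone, C8 tiglate, C10 carbinol, C11–C13 acrylate).
2. One α-methylbutenolide supplies C3–C6 and C15: its ring fixes the Z C4=C5 geometry, and after lactone reduction O6 re-lactonises onto C12 to give the α-methylene-γ-lactone.
3. Key disconnection C6–C7: dearomatising vinylogous allylic alkylation of 3-methyl-2-silyloxyfuran (made from 3-methyl-2-furoic acid) with a Morita–Baylis–Hillman carbonate, which sets C6 and C7 and brings in C11–C13.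
4. The carbonate comes from tert-butyl acrylate and an α-tigloyloxy aldehyde; C8 is set by a proline aldol and C10 by chelation-controlled 1-ethoxyvinyl addition (the enol ether masks the C1 ketone).
5. Ring order: furan → butenolide → α-methylene-γ-butyrolactone → cyclodecene.

Assumption: 2-(triethylsilyloxy)acetaldehyde is treated as a purchasable reagent, like its catalogue tert-butyldimethylsilyl analogue.

**Route**

Step 1
Reactants: 1 3-methylfuran-2-carboxylic acid
Product: 3 3-methylfuran-2(5H)-one, via 5-hydroxy-3-methylfuran-2(5H)-one 2 (not isolated)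
Conditions: O2, hν (visible), rose bengal (cat.), MeOH, 0 °C; then NaBH4, 0 °C; then aq. HCl, rt
Reagents that add atoms: oxygen O=O
Why: Dye-sensitised [4+2] addition of singlet oxygen to the furan and decarboxylative collapse of the endoperoxide (furoic acid photooxygenation) give the γ-hydroxybutenolide, whose open aldehyde form is reduced by borohydride and re-lactonises on acidification.

Step 2
Reactants: 3 3-methylfuran-2(5H)-one
Product: 4 trimethyl[(3-methylfuran-2-yl)oxy]silane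
Conditions: Me3SiOTf, Et3N, Et2O, 0 °C; distilled
Reagents that add atoms: trimethylsilyl trifluoromethanesulfonate C[Si](C)(C)OS(=O)(=O)C(F)(F)F
Why: Soft enolisation of the butenolide (silyl triflate/amine) gives the aromatic 2-silyloxyfuran, a vinylogous silyl ketene acetal that is nucleophilic at C5.

Step 3
Reactants: 5 2-(triethylsilyloxy)acetaldehyde; 6 acetone
Product: 7 (4R)-4-hydroxy-5-(triethylsilyloxy)pentan-2-one
Conditions: L-proline (30 mol %), acetone/DMSO 4:1, 4 °C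
Reagents that add atoms: none
Why: Proline-catalysed direct aldol reaction (enamine catalysis) of acetone with the α-oxygenated aldehyde sets C8 as R, by analogy with the (R)-aldols that L-proline gives with other aldehydes.

Step 4
Reactants: 7 (4R)-4-hydroxy-5-(triethylsilyloxy)pentan-2-one
Product: 8 (3R,5R)-2-ethoxy-3-methyl-6-(triethylsilyloxy)hex-1-ene-3,5-diol
Conditions: CH2=C(OEt)Li (ethyl vinyl ether, t-BuLi, THF, −78 → 0 °C), MgBr2·OEt2, THF, −78 °C; aq. NH4Cl
Reagents that add atoms: 1-ethoxyvinyllithium [Li]C(=C)OCC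
Why: Chelation-controlled (Cram-chelate, 1,3-anti) addition of an acyl-anion equivalent: magnesium bridges the C8 alkoxide and the ketone and the nucleophile enters anti to the C8 side chain, setting C10 as R, while the enol ether masks the C1 ketone.

Step 5
Reactants: 8 (3R,5R)-2-ethoxy-3-methyl-6-(triethylsilyloxy)hex-1-ene-3,5-diol
Product: 10 (2R,4R)-5-ethoxy-4-methyl-1,4-bis(triethylsilyloxy)hex-5-en-2-yl (2E)-2-methylbut-2-enoate, via secondary tiglate 9 (not isolated)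
Conditions: tigloyl chloride, pyridine, DMAP (cat.), CH2Cl2, 0 °C; then Et3SiOTf, 2,6-lutidine, −78 → 0 °C
Reagents that add atoms: (2E)-2-methylbut-2-enoyl chloride C/C=C(\C)C(=O)Cl; triethylsilyl trifluoromethanesulfonate CC[Si](CC)(CC)OS(=O)(=O)C(F)(F)F
Why: Nucleophile-catalysed acylation is selective for the secondary over the tertiary alcohol, and the tertiary alcohol is then capped as a silyl ether so that the aldehyde of step 6 cannot close to a lactol; no stereocentre is touched.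

Step 6
Reactants: 10 (2R,4R)-5-ethoxy-4-methyl-1,4-bis(triethylsilyloxy)hex-5-en-2-yl (2E)-2-methylbut-2-enoate
Product: 11 (2R,4R)-5-ethoxy-4-methyl-1-oxo-4-(triethylsilyloxy)hex-5-en-2-yl (2E)-2-methylbut-2-enoate
Conditions: (COCl)2, DMSO, CH2Cl2, −78 → −40 °C; Et3N, −78 → 0 °C; used crude
Reagents that add atoms: none
Why: Swern conditions cleave and oxidise a primary triethylsilyl ether in one operation (oxidative desilylation), while the tertiary silyl ether, the enol ether and the tiglate are inert.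

Step 7
Reactants: 11 (2R,4R)-5-ethoxy-4-methyl-1-oxo-4-(triethylsilyloxy)hex-5-en-2-yl (2E)-2-methylbut-2-enoate; 12 tert-butyl prop-2-enoate
Product: 13 tert-butyl (4R,6R)-7-ethoxy-3-hydroxy-6-methyl-2-methylidene-4-[(2E)-2-methylbut-2-enoyloxy]-6-(triethylsilyloxy)oct-7-enoate (both C3 epimers)
Conditions: DABCO (0.5 equiv), tert-butyl acrylate (neat, 5 equiv), MeOH (1 equiv), rt
Reagents that add atoms: none
Why: Morita–Baylis–Hillman reaction of the activated α-acyloxy aldehyde; the new carbinol centre (C7) forms as a mixture, which does not matter because it becomes planar in step 9.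

Step 8
Reactants: 13 tert-butyl (4R,6R)-7-ethoxy-3-hydroxy-6-methyl-2-methylidene-4-[(2E)-2-methylbut-2-enoyloxy]-6-(triethylsilyloxy)oct-7-enoate
Product: 14 tert-butyl (4R,6R)-3-[(tert-butoxycarbonyl)oxy]-7-ethoxy-6-methyl-2-methylidene-4-[(2E)-2-methylbut-2-enoyloxy]-6-(triethylsilyloxy)oct-7-enoate (both C3 epimers)
Conditions: Boc2O, DMAP (cat.), CH2Cl2, 0 °C → rt
Reagents that add atoms: di-tert-butyl dicarbonate CC(C)(C)OC(=O)OC(=O)OC(C)(C)C
Why: DMAP-catalysed acylation of the secondary allylic alcohol gives the Morita–Baylis–Hillman carbonate, the leaving group and internal base source for step 9.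

Step 9
Reactants: 14 tert-butyl (4R,6R)-3-[(tert-butoxycarbonyl)oxy]-7-ethoxy-6-methyl-2-methylidene-4-[(2E)-2-methylbut-2-enoyloxy]-6-(triethylsilyloxy)oct-7-enoate; 4 trimethyl[(3-methylfuran-2-yl)oxy]silane
Product: 15 tert-butyl (3R,4R,6R)-7-ethoxy-6-methyl-2-methylidene-4-[(2E)-2-methylbut-2-enoyloxy]-3-[(2R)-4-methyl-5-oxo-2,5-dihydrofuran-2-yl]-6-(triethylsilyloxy)oct-7-enoate
Conditions: (DHQD)2PHAL (10 mol %), 4 (1.5 equiv), toluene, 0 °C → rt
Reagents that add atoms: none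
Why: Lewis-base-catalysed asymmetric allylic alkylation of a Morita–Baylis–Hillman carbonate (SN2′–SN2′): the alkaloid expels tert-butyl carbonate, the tert-butoxide desilylates 4, and the furanolate attacks through C5 inside the chiral ammonium ion pair, which breaks the furan aromaticity and sets C6 (R) and C7 (R) under catalyst control (the pseudo-enantiomeric alkaloid is taken if the sense is opposite), the butenolide ring locking the future C4=C5 as Z.

Step 10
Reactants: 15 tert-butyl (3R,4R,6R)-7-ethoxy-6-methyl-2-methylidene-4-[(2E)-2-methylbut-2-enoyloxy]-3-[(2R)-4-methyl-5-oxo-2,5-dihydrofuran-2-yl]-6-(triethylsilyloxy)oct-7-enoate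
Product: 17 tert-butyl (3S,4R,6R)-3-[(1R,2Z)-1,4-dihydroxy-3-methylbut-2-en-1-yl]-7-ethoxy-6-methyl-2-methylidene-4-[(2E)-2-methylbut-2-enoyloxy]-6-(triethylsilyloxy)oct-7-enoate, via ring lactol 16 (not isolated)
Conditions: i-Bu2AlH (1.2 equiv), CH2Cl2, −78 °C; aq. KNaC4H4O6; then NaBH4, THF/MeOH, −20 °C
Reagents that add atoms: none
Why: Partial reduction of a lactone to its lactol at −78 °C is expected to outpace attack on the α-branched conjugated tiglate and the tert-butyl ester, and borohydride then reduces the open hydroxy-enal 1,2 to the enediol; the Z geometry comes from the ring and C6 is untouched (the C7 descriptor changes to S only through CIP priorities).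

Step 11
Reactants: 17 tert-butyl (3S,4R,6R)-3-[(1R,2Z)-1,4-dihydroxy-3-methylbut-2-en-1-yl]-7-ethoxy-6-methyl-2-methylidene-4-[(2E)-2-methylbut-2-enoyloxy]-6-(triethylsilyloxy)oct-7-enoate
Product: 19 (1R,3R)-3-hydroxy-1-[(2R,3R)-2-[(1Z)-3-hydroxy-2-methylprop-1-en-1-yl]-4-methylidene-5-oxooxolan-3-yl]-3-methyl-4-oxopentyl (2E)-2-methylbut-2-enoate, via seco hydroxy acid 18 (not isolated)
Conditions: CF3CO2H/CH2Cl2/H2O 10:10:1, 0 °C → rt; aq. NaHCO3
Reagents that add atoms: water O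
Why: Acidolysis cleaves the tert-butyl ester and the γ-hydroxy acid lactonises onto O6, the only free hydroxyl that can form a five-membered ring (O8 is acylated), while the same acid hydrolyses the silyl ether and the enol ether to the α-hydroxy methyl ketone; no stereocentre is touched.

Step 12
Reactants: 19 (1R,3R)-3-hydroxy-1-[(2R,3R)-2-[(1Z)-3-hydroxy-2-methylprop-1-en-1-yl]-4-methylidene-5-oxooxolan-3-yl]-3-methyl-4-oxopentyl (2E)-2-methylbut-2-enoate
Product: 20 (1R,3R)-1-[(2R,3R)-2-[(1Z)-3-bromo-2-methylprop-1-en-1-yl]-4-methylidene-5-oxooxolan-3-yl]-3-hydroxy-3-methyl-4-oxopentyl (2E)-2-methylbut-2-enoate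
Conditions: N-bromosuccinimide, Me2S, CH2Cl2, −20 → 0 °C
Reagents that add atoms: N-bromosuccinimide O=C1CCC(=O)N1Br
Why: Corey–Kim halogenation converts only the primary allylic alcohol into the bromide by SN2 displacement of the alkoxysulfonium ion, leaving the tertiary α-ketol and the Z olefin intact.

Step 13
Reactants: 20 (1R,3R)-1-[(2R,3R)-2-[(1Z)-3-bromo-2-methylprop-1-en-1-yl]-4-methylidene-5-oxooxolan-3-yl]-3-hydroxy-3-methyl-4-oxopentyl (2E)-2-methylbut-2-enoate
Product: 21 (3aR,4R,6R,10Z,11aR)-6-hydroxy-6,10-dimethyl-3-methylidene-2,7-dioxo-2,3,3a,4,5,6,7,8,9,11a-decahydrocyclodeca[b]furan-4-yl (2E)-2-methylbut-2-enoate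
Conditions: LiN(SiMe3)2 (2.2 equiv), THF, 0.002 M, −78 → −20 °C; aq. NH4Cl
Reagents that add atoms: none
Why: Intramolecular SN2 alkylation of a ketone enolate (macrocyclisation of the kind used for germacrane rings): C10 is quaternary so only the C2 methyl can enolise, the tertiary alkoxide formed first is a hindered spectator, the Z allylic bromide holds the ends close, and no stereocentre is formed.

**Compound list**

1 | 3-methylfuran-2-carboxylic acid | Cc1ccoc1C(=O)O | starting material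
2 | 5-hydroxy-3-methylfuran-2(5H)-one (racemic, not isolated) | CC1=CC(O)OC1=O | intermediate
3 | 3-methylfuran-2(5H)-one | CC1=CCOC1=O | intermediate
4 | trimethyl[(3-methylfuran-2-yl)oxy]silane | Cc1ccoc1O[Si](C)(C)C | intermediate
5 | 2-(triethylsilyloxy)acetaldehyde | O=CCO[Si](CC)(CC)CC | starting material
6 | acetone | CC(C)=O | starting material
7 | (4R)-4-hydroxy-5-(triethylsilyloxy)pentan-2-one | CC(=O)C[C@@H](O)CO[Si](CC)(CC)CC | intermediate
8 | (3R,5R)-2-ethoxy-3-methyl-6-(triethylsilyloxy)hex-1-ene-3,5-diol | CCOC(=C)[C@](C)(O)C[C@@H](O)CO[Si](CC)(CC)CC | intermediate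
9 | (2R,4R)-5-ethoxy-4-hydroxy-4-methyl-1-(triethylsilyloxy)hex-5-en-2-yl (2E)-2-methylbut-2-enoate (not isolated) | CCOC(=C)[C@](C)(O)C[C@@H](OC(=O)/C(C)=C/C)CO[Si](CC)(CC)CC | intermediate
10 | (2R,4R)-5-ethoxy-4-methyl-1,4-bis(triethylsilyloxy)hex-5-en-2-yl (2E)-2-methylbut-2-enoate | CCOC(=C)[C@](C)(O[Si](CC)(CC)CC)C[C@@H](OC(=O)/C(C)=C/C)CO[Si](CC)(CC)CC | intermediate
11 | (2R,4R)-5-ethoxy-4-methyl-1-oxo-4-(triethylsilyloxy)hex-5-en-2-yl (2E)-2-methylbut-2-enoate | CCOC(=C)[C@](C)(O[Si](CC)(CC)CC)C[C@@H](OC(=O)/C(C)=C/C)C=O | intermediate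
12 | tert-butyl prop-2-enoate | C=CC(=O)OC(C)(C)C | starting material
13 | tert-butyl (4R,6R)-7-ethoxy-3-hydroxy-6-methyl-2-methylidene-4-[(2E)-2-methylbut-2-enoyloxy]-6-(triethylsilyloxy)oct-7-enoate (both C3 epimers) | C=C(C(=O)OC(C)(C)C)C(O)[C@H](OC(=O)/C(C)=C/C)C[C@@](C)(O[Si](CC)(CC)CC)C(=C)OCC | intermediate
14 | tert-butyl (4R,6R)-3-[(tert-butoxycarbonyl)oxy]-7-ethoxy-6-methyl-2-methylidene-4-[(2E)-2-methylbut-2-enoyloxy]-6-(triethylsilyloxy)oct-7-enoate (both C3 epimers) | C=C(C(=O)OC(C)(C)C)C(OC(=O)OC(C)(C)C)[C@H](OC(=O)/C(C)=C/C)C[C@@](C)(O[Si](CC)(CC)CC)C(=C)OCC | intermediate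
15 | tert-butyl (3R,4R,6R)-7-ethoxy-6-methyl-2-methylidene-4-[(2E)-2-methylbut-2-enoyloxy]-3-[(2R)-4-methyl-5-oxo-2,5-dihydrofuran-2-yl]-6-(triethylsilyloxy)oct-7-enoate | C=C(C(=O)OC(C)(C)C)[C@@H]([C@H]1C=C(C)C(=O)O1)[C@H](OC(=O)/C(C)=C/C)C[C@@](C)(O[Si](CC)(CC)CC)C(=C)OCC | intermediate
16 | tert-butyl (3R,4R,6R)-7-ethoxy-3-[(2R)-5-hydroxy-4-methyl-2,5-dihydrofuran-2-yl]-6-methyl-2-methylidene-4-[(2E)-2-methylbut-2-enoyloxy]-6-(triethylsilyloxy)oct-7-enoate (lactol epimers, not isolated) | C=C(C(=O)OC(C)(C)C)[C@@H]([C@H]1C=C(C)C(O)O1)[C@H](OC(=O)/C(C)=C/C)C[C@@](C)(O[Si](CC)(CC)CC)C(=C)OCC | intermediate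
17 | tert-butyl (3S,4R,6R)-3-[(1R,2Z)-1,4-dihydroxy-3-methylbut-2-en-1-yl]-7-ethoxy-6-methyl-2-methylidene-4-[(2E)-2-methylbut-2-enoyloxy]-6-(triethylsilyloxy)oct-7-enoate | C=C(C(=O)OC(C)(C)C)[C@@H]([C@H](O)/C=C(/C)CO)[C@H](OC(=O)/C(C)=C/C)C[C@@](C)(O[Si](CC)(CC)CC)C(=C)OCC | intermediate
18 | (3S,4R,6R)-3-[(1R,2Z)-1,4-dihydroxy-3-methylbut-2-en-1-yl]-6-hydroxy-6-methyl-2-methylidene-4-[(2E)-2-methylbut-2-enoyloxy]-7-oxooctanoic acid (not isolated) | C=C(C(=O)O)[C@@H]([C@H](O)/C=C(/C)CO)[C@H](OC(=O)/C(C)=C/C)C[C@@](C)(O)C(C)=O | intermediate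
19 | (1R,3R)-3-hydroxy-1-[(2R,3R)-2-[(1Z)-3-hydroxy-2-methylprop-1-en-1-yl]-4-methylidene-5-oxooxolan-3-yl]-3-methyl-4-oxopentyl (2E)-2-methylbut-2-enoate | C=C1C(=O)O[C@H](/C=C(/C)CO)[C@H]1[C@H](OC(=O)/C(C)=C/C)C[C@@](C)(O)C(C)=O | intermediate
20 | (1R,3R)-1-[(2R,3R)-2-[(1Z)-3-bromo-2-methylprop-1-en-1-yl]-4-methylidene-5-oxooxolan-3-yl]-3-hydroxy-3-methyl-4-oxopentyl (2E)-2-methylbut-2-enoate | C=C1C(=O)O[C@H](/C=C(/C)CBr)[C@H]1[C@H](OC(=O)/C(C)=C/C)C[C@@](C)(O)C(C)=O | intermediate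
21 | (3aR,4R,6R,10Z,11aR)-6-hydroxy-6,10-dimethyl-3-methylidene-2,7-dioxo-2,3,3a,4,5,6,7,8,9,11a-decahydrocyclodeca[b]furan-4-yl (2E)-2-methylbut-2-enoate | C=C1C(=O)O[C@@H]2/C=C(/C)CCC(=O)[C@](C)(O)C[C@@H](OC(=O)/C(C)=C/C)[C@@H]12 | target

**Step count and risks**

Total steps: 13. Longest linear sequence: 11 steps (steps 3–13, from 5 and 6); the furan branch (steps 1–2) joins at step 9.

Step 7 (Morita–Baylis–Hillman coupling). The α-acyloxy aldehyde can epimerise at C8 under amine catalysis, and the hindered tert-butyl acrylate reacts slowly. The fallback sets out from 11 and returns at 13. It is a vinylalumination: tert-butyl propiolate is hydroaluminated with i-Bu2AlH and N-methylmorpholine N-oxide, and the resulting [1-(tert-butoxycarbonyl)vinyl]aluminium reagent adds to 11 at −78 °C without any base to give 13 directly. No new compound arises on this way (F0).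

Step 9 (dearomatising allylic alkylation). The branched aliphatic carbonate may be attacked at its CH2 terminus (linear product), or the catalyst may not override the C8 centre. The fallback sets out from 11 and returns at 15; it makes the C6–C7 bond by an iminium-catalysed Mukaiyama–Michael addition instead.
- Wittig reaction of 11 with Ph3P=CHCHO gives (2E,4R,6R)-7-ethoxy-6-methyl-1-oxo-6-(triethylsilyloxy)octa-2,7-dien-4-yl (2E)-2-methylbut-2-enoate F1.
- Addition of 4 under (2R,5R)-5-benzyl-2-tert-butyl-3-methylimidazolidin-4-one 2,4-dinitrobenzoate catalysis (CH2Cl2/H2O, −70 °C) gives (3R,4R,6R)-7-ethoxy-6-methyl-3-[(2R)-4-methyl-5-oxo-2,5-dihydrofuran-2-yl]-1-oxo-6-(triethylsilyloxy)oct-7-en-4-yl (2E)-2-methylbut-2-enoate F2.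
- α-Methylenation with aqueous formaldehyde and pyrrolidine/propionic acid gives (3R,4R,6R)-7-ethoxy-6-methyl-2-methylidene-3-[(2R)-4-methyl-5-oxo-2,5-dihydrofuran-2-yl]-1-oxo-6-(triethylsilyloxy)oct-7-en-4-yl (2E)-2-methylbut-2-enoate F3.
- Buffered NaClO2/NaH2PO4/2-methylbut-2-ene oxidation gives (3R,4R,6R)-7-ethoxy-6-methyl-2-methylidene-4-[(2E)-2-methylbut-2-enoyloxy]-3-[(2R)-4-methyl-5-oxo-2,5-dihydrofuran-2-yl]-6-(triethylsilyloxy)oct-7-enoic acid F4.
- O-tert-Butyl-N,N′-diisopropylisourea converts F4 into 15.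

Step 13 (macrocyclisation). The α-methylene lactone is a Michael acceptor and its C7–H is acidic, so a strong base may cause conjugate addition, isomerisation to the endocyclic butenolide or oligomerisation before the ten-membered ring closes. The fallback sets out from 19 and returns at 21; it closes the ring through a neutral π-allyl route.
- Methyl chloroformate/pyridine on 19 gives (1R,3R)-3-hydroxy-1-[(2R,3R)-2-[(1Z)-3-[(methoxycarbonyl)oxy]-2-methylprop-1-en-1-yl]-4-methylidene-5-oxooxolan-3-yl]-3-methyl-4-oxopentyl (2E)-2-methylbut-2-enoate F5.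
- Me3SiOTf/Et3N gives (1R,3R)-1-[(2R,3R)-2-[(1Z)-3-[(methoxycarbonyl)oxy]-2-methylprop-1-en-1-yl]-4-methylidene-5-oxooxolan-3-yl]-3-methyl-3,4-bis(trimethylsilyloxy)pent-4-en-1-yl (2E)-2-methylbut-2-enoate F6.
- Pd2(dba)3/Ph2PCH2CH2PPh2 (zerovalent palladium, THF, 0.002 M, 50 °C) ionises the carbonate, the methoxide set free unmasks the enolate, and C2 attacks the allyl terminus C3 to give (3aR,4R,6R,10Z,11aR)-6,10-dimethyl-3-methylidene-2,7-dioxo-6-(trimethylsilyloxy)-2,3,3a,4,5,6,7,8,9,11a-decahydrocyclodeca[b]furan-4-yl (2E)-2-methylbut-2-enoate F7.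
- Citric acid in MeOH then gives 21.
- The risk of this fallback is erosion of the Z geometry through π-allyl isomerisation.

**Further compounds**

F0 | step 7 | none | none
F1 | step 9 | (2E,4R,6R)-7-ethoxy-6-methyl-1-oxo-6-(triethylsilyloxy)octa-2,7-dien-4-yl (2E)-2-methylbut-2-enoate | O=C/C=C/[C@H](OC(=O)/C(C)=C/C)C[C@@](C)(O[Si](CC)(CC)CC)C(=C)OCC
F2 | step 9 | (3R,4R,6R)-7-ethoxy-6-methyl-3-[(2R)-4-methyl-5-oxo-2,5-dihydrofuran-2-yl]-1-oxo-6-(triethylsilyloxy)oct-7-en-4-yl (2E)-2-methylbut-2-enoate | O=CC[C@@H]([C@H]1C=C(C)C(=O)O1)[C@H](OC(=O)/C(C)=C/C)C[C@@](C)(O[Si](CC)(CC)CC)C(=C)OCC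
F3 | step 9 | (3R,4R,6R)-7-ethoxy-6-methyl-2-methylidene-3-[(2R)-4-methyl-5-oxo-2,5-dihydrofuran-2-yl]-1-oxo-6-(triethylsilyloxy)oct-7-en-4-yl (2E)-2-methylbut-2-enoate | C=C(C=O)[C@@H]([C@H]1C=C(C)C(=O)O1)[C@H](OC(=O)/C(C)=C/C)C[C@@](C)(O[Si](CC)(CC)CC)C(=C)OCC
F4 | step 9 | (3R,4R,6R)-7-ethoxy-6-methyl-2-methylidene-4-[(2E)-2-methylbut-2-enoyloxy]-3-[(2R)-4-methyl-5-oxo-2,5-dihydrofuran-2-yl]-6-(triethylsilyloxy)oct-7-enoic acid | C=C(C(=O)O)[C@@H]([C@H]1C=C(C)C(=O)O1)[C@H](OC(=O)/C(C)=C/C)C[C@@](C)(O[Si](CC)(CC)CC)C(=C)OCC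
F5 | step 13 | (1R,3R)-3-hydroxy-1-[(2R,3R)-2-[(1Z)-3-[(methoxycarbonyl)oxy]-2-methylprop-1-en-1-yl]-4-methylidene-5-oxooxolan-3-yl]-3-methyl-4-oxopentyl (2E)-2-methylbut-2-enoate | C=C1C(=O)O[C@H](/C=C(/C)COC(=O)OC)[C@H]1[C@H](OC(=O)/C(C)=C/C)C[C@@](C)(O)C(C)=O
F6 | step 13 | (1R,3R)-1-[(2R,3R)-2-[(1Z)-3-[(methoxycarbonyl)oxy]-2-methylprop-1-en-1-yl]-4-methylidene-5-oxooxolan-3-yl]-3-methyl-3,4-bis(trimethylsilyloxy)pent-4-en-1-yl (2E)-2-methylbut-2-enoate | C=C1C(=O)O[C@H](/C=C(/C)COC(=O)OC)[C@H]1[C@H](OC(=O)/C(C)=C/C)C[C@@](C)(O[Si](C)(C)C)C(=C)O[Si](C)(C)C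
F7 | step 13 | (3aR,4R,6R,10Z,11aR)-6,10-dimethyl-3-methylidene-2,7-dioxo-6-(trimethylsilyloxy)-2,3,3a,4,5,6,7,8,9,11a-decahydrocyclodeca[b]furan-4-yl (2E)-2-methylbut-2-enoate | C=C1C(=O)O[C@@H]2/C=C(/C)CCC(=O)[C@](C)(O[Si](C)(C)C)C[C@@H](OC(=O)/C(C)=C/C)[C@@H]12
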